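## Retrosynthetic overview

1. The threo glycerol unit (C7''–C8'') is disconnected last, to an Evans syn-aldol between an aryloxyacetyl imide on O4' of the central ring and silylated syringaldehyde. Ring A (C7–O–C9'–C8'–C8) is then traced back to a γ-lactone with its carbonyl at C9'.
2. The strategy rests on ring B (O–C9–C8–C8'–C7'): the benzylic carbon C7' is the fifth atom from the fusion carbon C8' and holds its syringyl ring on the concave face of the cis-fused 3,7-dioxabicyclo[3.3.0]octane, the epimer that acid equilibration does not deliver. The C8'–C7' bond is therefore cut to a rhodium carbene at C8' and a C7'–H bond of a syringylmethyl ether on C9.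
3. The α-diazo lactone comes from a trans 4-(hydroxymethyl)-5-aryl-γ-butyrolactone; C7 and C8 are set by an Evans syn-aldol of a succinate imide with silylated vanillin, followed by lactonisation.
4. Ring order: γ-lactone (later ring A), then ring B by C–H insertion, then ring A by reduction and closure through the C9' mesylate; the side chain is built last.

Key step: step 11

Remarks on the chemistry:
- Lignan locants are used: C7–C9 for the guaiacyl unit, C7'–C9' for the central syringyl unit, C7''–C9'' for the terminal syringylglycerol unit. The target is read as (7R,8S,7'S,8'S) with the guaiacyl ring exo and the syringyl ring endo, and (7''R,8''R) threo in the side chain.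
- The central phenol is carried as an allyl ether. It is removed with zerovalent palladium, so no hydrogenolysis step is needed that could also cleave the benzylic C–O bonds of the furofuran.
- Both enantiomers of 4-benzyl-1,3-oxazolidin-2-one, methyl 4-chloro-4-oxobutanoate and bromoacetyl bromide are assumed to be commercial.

## Route

Step 1
Reactants: 1 vanillin
Product: 2 3-methoxy-4-(triisopropylsilyloxy)benzaldehyde
Conditions: iPr3SiCl, imidazole, DMF, rt
Reagents that add atoms: triisopropylsilyl chloride, CC(C)[Si](Cl)(C(C)C)C(C)C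
Why: Imidazole-promoted O-silylation of the phenol (silyl ether formation) masks the acidic OH for the boron aldol and gives an aryl silyl ether that should last through the base, hydride and carbene steps until fluoride is applied at the end.

Step 2
Reactants: 3 (R)-4-benzyl-1,3-oxazolidin-2-one; 4 methyl 4-chloro-4-oxobutanoate
Product: 5 methyl 4-[(4R)-4-benzyl-2-oxo-1,3-oxazolidin-3-yl]-4-oxobutanoate
Conditions: n-BuLi, THF, −78 °C; then 4, −78 → 0 °C
Reagents that add atoms: none
Why: N-Acylation of the lithiated oxazolidinone occurs at the acid chloride, which is far more electrophilic than the methyl ester, and installs the (R)-auxiliary that will direct the aldol.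

Step 3
Reactants: 5 succinate imide; 2 silylated vanillin
Product: 7 (4R)-4-benzyl-3-{(2R,3R)-2-[3-methoxy-4-(triisopropylsilyloxy)phenyl]-5-oxooxolane-3-carbonyl}-1,3-oxazolidin-2-one (trans lactone imide), via syn-aldol adduct 6 (not isolated)
Conditions: Bu2BOTf, iPr2NEt, CH2Cl2, 0 °C; 2, −78 → 0 °C; H2O2, pH 7 buffer, MeOH; then PPTS (cat.), PhMe, 50 °C
Reagents that add atoms: none
Why: Evans syn-aldol reaction: the Z boron enolate of the imide (the ester is not enolised) adds to 2 through a chair Zimmerman–Traxler transition state on the enolate face away from the benzyl group of the (R)-auxiliary, which sets C8 and C7 (3R,4R in 6), and the C7 hydroxyl then closes onto the methyl ester (lactonisation) to give the trans 4,5-disubstituted lactone.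

Step 4
Reactants: 7 trans lactone imide
Product: 8 (2R,3R)-2-[3-methoxy-4-(triisopropylsilyloxy)phenyl]-5-oxooxolane-3-carboxylic acid
Conditions: LiOH, H2O2, THF/H2O, 0 °C; Na2SO3; then 1 M HCl
Reagents that add atoms: hydrogen peroxide, OO
Why: Auxiliary cleavage with lithium hydroperoxide, which attacks the exocyclic imide carbonyl in preference to the ring carbamate, frees the acid, and the acidic work-up recloses any lactone opened by hydroxide, so C7 and C8 are not disturbed (the trans acid is also the more stable epimer).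

Step 5
Reactants: 8 trans lactone acid
Product: 9 (4S,5R)-4-(hydroxymethyl)-5-[3-methoxy-4-(triisopropylsilyloxy)phenyl]oxolan-2-one
Conditions: BH3·SMe2, THF, 0 °C → rt; MeOH quench
Reagents that add atoms: none
Why: Chemoselective borane reduction: the carboxylic acid is reduced through its acyloxyborane far faster than the lactone, and the non-basic medium avoids migration of the lactone to the new primary hydroxyl.

Step 6
Reactants: 10 syringaldehyde
Product: 11 3,5-dimethoxy-4-(prop-2-enyloxy)benzaldehyde
Conditions: allyl bromide, K2CO3, DMF, rt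
Reagents that add atoms: allyl bromide, C=CCBr
Why: Williamson O-alkylation of the phenoxide gives an allyl ether that can later be removed without hydrogen.

Step 7
Reactants: 11 allyl-protected syringaldehyde
Product: 12 [3,5-dimethoxy-4-(prop-2-enyloxy)phenyl]methanol
Conditions: NaBH4, MeOH, 0 °C
Reagents that add atoms: none
Why: Sodium borohydride reduction of the aryl aldehyde to the benzylic alcohol.

Step 8
Reactants: 12 benzylic alcohol
Product: 13 3,5-dimethoxy-4-(prop-2-enyloxy)benzyl 2,2,2-trichloroacetimidate
Conditions: Cl3CCN, DBU (cat.), CH2Cl2, 0 °C; used crude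
Reagents that add atoms: trichloroacetonitrile, ClC(Cl)(Cl)C#N
Why: Base-catalysed addition of the alcohol to trichloroacetonitrile (trichloroacetimidate formation) turns the benzylic hydroxyl into a leaving group that can be activated by acid.

Step 9
Reactants: 9 hydroxymethyl lactone; 13 trichloroacetimidate
Product: 14 (4S,5R)-4-{[3,5-dimethoxy-4-(prop-2-enyloxy)benzyl]oxymethyl}-5-[3-methoxy-4-(triisopropylsilyloxy)phenyl]oxolan-2-one
Conditions: TfOH (cat.), 4 Å MS, CH2Cl2, −40 → 0 °C
Reagents that add atoms: none
Why: Acid-catalysed benzylation with a trichloroacetimidate: the protonated imidate delivers the electron-rich benzyl group to the primary hydroxyl of 9 without forming an alkoxide, which would attack the lactone, and no stereocentre is involved.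

Step 10
Reactants: 14 lactone ether
Product: 16 (4S,5R)-3-diazo-4-{[3,5-dimethoxy-4-(prop-2-enyloxy)benzyl]oxymethyl}-5-[3-methoxy-4-(triisopropylsilyloxy)phenyl]oxolan-2-one (trans α-diazo lactone), via trifluoroacetyl lactone 15 (not isolated)
Conditions: LiN(SiMe3)2, THF, −78 °C; CF3CO2CH2CF3; aq. HCl work-up; then MsN3, Et3N, H2O, MeCN, rt
Reagents that add atoms: methanesulfonyl azide, CS(=O)(=O)N=[N+]=[N-]
Why: Detrifluoroacetylative diazo transfer: the lactone enolate, which can form only at C8', is C-trifluoroacetylated, the resulting 1,3-dicarbonyl compound accepts the diazo group from the sulfonyl azide and the trifluoroacetyl group leaves as the N-sulfonyl amide, while C7 and C8 carry no acidic hydrogen and keep their configuration.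

Step 11
Reactants: 16 trans α-diazo lactone
Product: 17 furofuranone with C9' carbonyl, (7R,8S,7'S,8'R), 7-aryl exo and 7'-aryl endo on the cis-fused 3,7-dioxabicyclo[3.3.0]octanone
Conditions: Rh2(OAc)4 (2 mol %), CH2Cl2, reflux, slow addition of 16 at high dilution
Reagents that add atoms: none
Why: With Rh2(OAc)4 the diazo lactone loses N2 to give an electrophilic rhodium carbene at C8', which inserts into one benzylic C7'–H bond of the ether through a three-centre, hydride-transfer-like transition state and so forms the C8'–C7' bond. The closest known reaction type is the dirhodium-tetracarboxylate-catalysed 1,5 C–H insertion of α-diazo-γ-butyrolactones into benzylic ether C–H bonds, which gives endo,exo-furofuranones. Ring B (O, C9, C8, C8', C7') closes in the 1,5-insertion mode through a five-membered cyclic transition state, the only five-ring path open to the carbene. C8' can only become cis-fused because the tether hangs from C8, and at C7' the aryl group is expected to turn away from the carboxylate wall of the catalyst toward the lactone, which places it on the concave face. The step needs chemoselectivity for this C–H bond over 1,2-hydride shift from C8, ylide formation at the ether oxygen and cyclopropanation of the allyl group, and it needs the endo sense at C7'; the C7'–H bond is activated by the ether oxygen and the electron-rich ring, the allyl group cannot reach the carbene within the molecule, and slow addition at high dilution suppresses bimolecular reactions.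

Step 12
Reactants: 17 furofuranone
Product: 18 (R)-{(3S,4S,5S)-5-[3,5-dimethoxy-4-(prop-2-enyloxy)phenyl]-4-(hydroxymethyl)oxolan-3-yl}[3-methoxy-4-(triisopropylsilyloxy)phenyl]methanol (C7/C9' diol with ring B intact)
Conditions: LiAlH4, THF, 0 °C
Reagents that add atoms: none
Why: Hydride reduction of the lactone (acyl C–O cleavage) gives the C7/C9' diol, and the C7–O bond and all four stereocentres are untouched.

Step 13
Reactants: 18 diol
Product: 20 furofuran allyl ether (7R,8S,7'S,8'S) with 7-[3-methoxy-4-(triisopropylsilyloxy)phenyl] exo and 7'-[3,5-dimethoxy-4-(prop-2-enyloxy)phenyl] endo, via primary mesylate 19 (not isolated)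
Conditions: MsCl, pyridine, CH2Cl2, 0 °C → rt
Reagents that add atoms: none
Why: Selective sulfonylation of the primary C9' hydroxyl followed by intramolecular Williamson etherification (5-exo-tet) by the C7 hydroxyl recloses ring A at the primary carbon, so C7 keeps its configuration and the guaiacyl group stays exo, and the basic medium does not epimerise the endo aryl at C7'.

Step 14
Reactants: 20 furofuran allyl ether
Product: 21 furofuran phenol (7R,8S,7'S,8'S) with 7'-(4-hydroxy-3,5-dimethoxyphenyl) endo
Conditions: Pd(PPh3)4 (cat.), morpholine, THF, rt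
Reagents that add atoms: none
Why: Tsuji–Trost deallylation: zerovalent palladium ionises the aryl allyl ether to a π-allyl complex that morpholine captures, which frees the hindered phenol without hydrogen or acid and so leaves the benzylic C–O bonds of the furofuran and the silyl ether alone.

Step 15
Reactants: 22 (S)-4-benzyl-1,3-oxazolidin-2-one; 23 bromoacetyl bromide
Product: 24 (S)-4-benzyl-3-(bromoacetyl)-1,3-oxazolidin-2-one
Conditions: n-BuLi, THF, −78 °C; then 23, −78 °C
Reagents that add atoms: none
Why: N-Acylation of the lithiated oxazolidinone at the acyl bromide, which reacts far faster than the alkyl bromide at low temperature.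

Step 16
Reactants: 21 furofuran phenol; 24 bromoacetyl imide
Product: 25 aryloxyacetyl imide: (4S)-4-benzyl-3-(aryloxyacetyl)-1,3-oxazolidin-2-one in which the aryl group is the central syringyl ring of the furofuran, linked through O4'
Conditions: K2CO3, acetone, rt → 40 °C
Reagents that add atoms: none
Why: Williamson etherification: the phenoxide displaces bromide from the α-bromo imide in an SN2 reaction that is much faster than acyl transfer from the imide, and it installs C8'', C9'' and the (S)-auxiliary in one operation.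

Step 17
Reactants: 10 syringaldehyde
Product: 26 4-(tert-butyldimethylsilyloxy)-3,5-dimethoxybenzaldehyde
Conditions: tBuMe2SiCl, imidazole, DMF, rt
Reagents that add atoms: tert-butyldimethylsilyl chloride, CC(C)(C)[Si](C)(C)Cl
Why: Imidazole-promoted silylation protects the phenol of the aldehyde for the aldol and falls to fluoride together with the other silyl ether.

Step 18
Reactants: 25 aryloxyacetyl imide; 26 silylated syringaldehyde
Product: 27 syn-aldol adduct (8''S,7''R; the same spatial arrangement as 8''R,7''R in the target) with the (4S)-auxiliary on C9''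
Conditions: Bu2BOTf, iPr2NEt, CH2Cl2, −78 → 0 °C; 26, −78 → 0 °C; H2O2, pH 7 buffer, MeOH
Reagents that add atoms: none
Why: Evans syn-aldol reaction of an aryloxyacetyl imide: the Z boron enolate adds to 26 through a chair Zimmerman–Traxler transition state on the face away from the benzyl group of the (S)-auxiliary, which sets C8'' and C7'' in the syn (threo) relationship with the spatial arrangement of the target.

Step 19
Reactants: 27 syn-aldol adduct
Product: 28 bis-silylated target: threo (7''R,8''R) C7''/C9'' diol
Conditions: LiBH4, THF, 0 °C → rt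
Reagents that add atoms: none
Why: Reductive removal of the auxiliary: LiBH4 reduces the activated imide carbonyl to the primary alcohol C9'' without touching C8'' or C7'' (the descriptor at C8'' changes to R only because C9'' drops in priority).

Step 20
Reactants: 28 bis-silylated target
Product: 29 target CNP0317965.1
Conditions: Bu4NF, AcOH, THF, 0 °C → rt
Reagents that add atoms: none
Why: Fluoride-mediated desilylation cleaves both aryl silyl ethers, and the acetic acid buffer keeps the medium close to neutral so that the free phenols do not open or epimerise the furofuran.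

## Compound list

1 | vanillin | COc1cc(C=O)ccc1O | starting material
2 | 3-methoxy-4-(triisopropylsilyloxy)benzaldehyde | COc1cc(C=O)ccc1O[Si](C(C)C)(C(C)C)C(C)C | intermediate
3 | (R)-4-benzyl-1,3-oxazolidin-2-one | O=C1N[C@H](Cc2ccccc2)CO1 | starting material
4 | methyl 4-chloro-4-oxobutanoate | COC(=O)CCC(Cl)=O | starting material
5 | methyl 4-[(4R)-4-benzyl-2-oxo-1,3-oxazolidin-3-yl]-4-oxobutanoate | COC(=O)CCC(=O)N1[C@H](Cc2ccccc2)COC1=O | intermediate
6 | methyl (3R,4R)-3-[(4R)-4-benzyl-2-oxo-1,3-oxazolidine-3-carbonyl]-4-hydroxy-4-[3-methoxy-4-(triisopropylsilyloxy)phenyl]butanoate (syn-aldol adduct) | COC(=O)C[C@@H](C(=O)N1[C@H](Cc2ccccc2)COC1=O)[C@@H](O)c1ccc(O[Si](C(C)C)(C(C)C)C(C)C)c(OC)c1 | intermediate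
7 | (4R)-4-benzyl-3-{(2R,3R)-2-[3-methoxy-4-(triisopropylsilyloxy)phenyl]-5-oxooxolane-3-carbonyl}-1,3-oxazolidin-2-one | COc1cc([C@@H]2OC(=O)C[C@H]2C(=O)N2[C@H](Cc3ccccc3)COC2=O)ccc1O[Si](C(C)C)(C(C)C)C(C)C | intermediate
8 | (2R,3R)-2-[3-methoxy-4-(triisopropylsilyloxy)phenyl]-5-oxooxolane-3-carboxylic acid | COc1cc([C@@H]2OC(=O)C[C@H]2C(O)=O)ccc1O[Si](C(C)C)(C(C)C)C(C)C | intermediate
9 | (4S,5R)-4-(hydroxymethyl)-5-[3-methoxy-4-(triisopropylsilyloxy)phenyl]oxolan-2-one | COc1cc([C@@H]2OC(=O)C[C@H]2CO)ccc1O[Si](C(C)C)(C(C)C)C(C)C | intermediate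
10 | syringaldehyde | COc1cc(C=O)cc(OC)c1O | starting material
11 | 3,5-dimethoxy-4-(prop-2-enyloxy)benzaldehyde | COc1cc(C=O)cc(OC)c1OCC=C | intermediate
12 | [3,5-dimethoxy-4-(prop-2-enyloxy)phenyl]methanol | COc1cc(CO)cc(OC)c1OCC=C | intermediate
13 | 3,5-dimethoxy-4-(prop-2-enyloxy)benzyl 2,2,2-trichloroacetimidate | COc1cc(COC(=N)C(Cl)(Cl)Cl)cc(OC)c1OCC=C | intermediate
14 | (4S,5R)-4-{[3,5-dimethoxy-4-(prop-2-enyloxy)benzyl]oxymethyl}-5-[3-methoxy-4-(triisopropylsilyloxy)phenyl]oxolan-2-one | COc1cc([C@@H]2OC(=O)C[C@H]2COCc2cc(OC)c(OCC=C)c(OC)c2)ccc1O[Si](C(C)C)(C(C)C)C(C)C | intermediate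
15 | 3-(trifluoroacetyl) derivative of 14 (C8' unassigned, enolisable) | COc1cc([C@@H]2OC(=O)C(C(=O)C(F)(F)F)[C@H]2COCc2cc(OC)c(OCC=C)c(OC)c2)ccc1O[Si](C(C)C)(C(C)C)C(C)C | intermediate
16 | (4S,5R)-3-diazo-4-{[3,5-dimethoxy-4-(prop-2-enyloxy)benzyl]oxymethyl}-5-[3-methoxy-4-(triisopropylsilyloxy)phenyl]oxolan-2-one | COc1cc([C@@H]2OC(=O)C(=[N+]=[N-])[C@H]2COCc2cc(OC)c(OCC=C)c(OC)c2)ccc1O[Si](C(C)C)(C(C)C)C(C)C | intermediate
17 | furofuranone (7R,8S,7'S,8'R), C9' carbonyl, 7-aryl exo, 7'-aryl endo | COc1cc([C@@H]2OC(=O)[C@@H]3[C@H]2CO[C@@H]3c2cc(OC)c(OCC=C)c(OC)c2)ccc1O[Si](C(C)C)(C(C)C)C(C)C | intermediate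
18 | (R)-{(3S,4S,5S)-5-[3,5-dimethoxy-4-(prop-2-enyloxy)phenyl]-4-(hydroxymethyl)oxolan-3-yl}[3-methoxy-4-(triisopropylsilyloxy)phenyl]methanol | COc1cc([C@H](O)[C@@H]2CO[C@H](c3cc(OC)c(OCC=C)c(OC)c3)[C@@H]2CO)ccc1O[Si](C(C)C)(C(C)C)C(C)C | intermediate
19 | C9' methanesulfonate of 18 | COc1cc([C@H](O)[C@@H]2CO[C@H](c3cc(OC)c(OCC=C)c(OC)c3)[C@@H]2COS(C)(=O)=O)ccc1O[Si](C(C)C)(C(C)C)C(C)C | intermediate
20 | furofuran allyl ether (7R,8S,7'S,8'S), 7-aryl exo, 7'-aryl endo | COc1cc([C@@H]2OC[C@@H]3[C@H]2CO[C@@H]3c2cc(OC)c(OCC=C)c(OC)c2)ccc1O[Si](C(C)C)(C(C)C)C(C)C | intermediate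
21 | furofuran phenol (7R,8S,7'S,8'S) with free 4'-OH | COc1cc([C@@H]2OC[C@@H]3[C@H]2CO[C@@H]3c2cc(OC)c(O)c(OC)c2)ccc1O[Si](C(C)C)(C(C)C)C(C)C | intermediate
22 | (S)-4-benzyl-1,3-oxazolidin-2-one | O=C1N[C@@H](Cc2ccccc2)CO1 | starting material
23 | bromoacetyl bromide | BrCC(Br)=O | starting material
24 | (S)-4-benzyl-3-(bromoacetyl)-1,3-oxazolidin-2-one | O=C(CBr)N1[C@@H](Cc2ccccc2)COC1=O | intermediate
25 | aryloxyacetyl imide of 21 with the (4S)-auxiliary | COc1cc([C@@H]2OC[C@@H]3[C@H]2CO[C@@H]3c2cc(OC)c(OCC(=O)N3[C@@H](Cc4ccccc4)COC3=O)c(OC)c2)ccc1O[Si](C(C)C)(C(C)C)C(C)C | intermediate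
26 | 4-(tert-butyldimethylsilyloxy)-3,5-dimethoxybenzaldehyde | COc1cc(C=O)cc(OC)c1O[Si](C)(C)C(C)(C)C | intermediate
27 | syn-aldol adduct (8''S,7''R) with the (4S)-auxiliary on C9'' | COc1cc([C@@H]2OC[C@@H]3[C@H]2CO[C@@H]3c2cc(OC)c(O[C@H](C(=O)N3[C@@H](Cc4ccccc4)COC3=O)[C@H](O)c3cc(OC)c(O[Si](C)(C)C(C)(C)C)c(OC)c3)c(OC)c2)ccc1O[Si](C(C)C)(C(C)C)C(C)C | intermediate
28 | bis-silylated target, threo (7''R,8''R) diol | COc1cc([C@@H]2OC[C@@H]3[C@H]2CO[C@@H]3c2cc(OC)c(O[C@H](CO)[C@H](O)c3cc(OC)c(O[Si](C)(C)C(C)(C)C)c(OC)c3)c(OC)c2)ccc1O[Si](C(C)C)(C(C)C)C(C)C | intermediate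
29 | CNP0317965.1 | COc1cc([C@@H]2OC[C@@H]3[C@H]2CO[C@@H]3c2cc(OC)c(O[C@H](CO)[C@H](O)c3cc(OC)c(O)c(OC)c3)c(OC)c2)ccc1O | target

## Step count and risks

Total step count: 20. Longest linear sequence: 14 steps (steps 1, 3, 4, 5, 9, 10, 11, 12, 13, 14, 16, 18, 19, 20).

Steps most likely to fail:

1. Step 11 (carbene C–H insertion). The carbene may be lost to 1,2-hydride shift from C8, to ylide formation at the ether oxygen or to bimolecular attack on the allyl group, or the facial preference at C7' may be too weak and give the exo aryl epimer. The fallback sets out from 9 and 11 and comes back at 17. Compound 9 is silylated (Et3SiCl, imidazole, DMF) to the triethylsilyl ether F1. The lithium enolate of F1 (LiN(SiMe3)2, THF, −78 °C) is added to aldehyde 11 to give the aldol adducts F2 as a mixture at C8' and C7'. Oxidation with Dess–Martin periodinane gives the β-keto lactone F3, in which C8' can epimerise. Treatment of F3 with Et3SiH and BF3·OEt2 (CH2Cl2, −78 °C) should let the C9 silyl ether oxygen close onto the ketone. The cis-fused bicyclic oxocarbenium ion at C7' should then be reduced by the silane from its convex face, which puts the aryl group endo and gives 17. This is a reductive etherification of a silyloxy ketone, a known reaction type.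

2. Step 18 (glycolate-type aldol on the furofuran). The boron Lewis acid may open or epimerise the endo aryl ether at C7', enolisation of the bulky imide may stay incomplete, or the electron-rich aldehyde may add slowly with loss of selectivity. The fallback sets out from 21 and 26 and comes back at 28. Aldehyde 26 is homologated with ethyl diazoacetate and NbCl5 (cat.) (Roskamp reaction) to the β-keto ester F4. Bromination with N-bromosuccinimide gives the α-bromo β-keto ester F5. Phenol 21 is alkylated with F5 (K2CO3, acetone) to the α-aryloxy β-keto ester F6, whose C8'' epimers interconvert through the enol. Asymmetric transfer hydrogenation with dynamic kinetic resolution (RuCl(p-cymene)[(S,S)-TsDPEN], HCO2H/Et3N; catalyst enantiomer chosen to give 7''R) should deliver the syn hydroxy ester F7. Reduction of F7 with LiBH4 gives 28.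

3. Step 9 (imidate etherification). The acid may rearrange the imidate to the N-benzyl trichloroacetamide before it is captured, or may ionise the benzylic lactone C7–O bond and let the lactone migrate. The fallback sets out from 12 and 9 and comes back at 14. Alcohol 12 is converted with PBr3 (Et2O, 0 °C) to the benzylic bromide F8. F8 is joined to 9 with AgOTf and 2,6-di-tert-butyl-4-methylpyridine (CH2Cl2, −20 °C → rt), a silver-assisted etherification in a buffered medium without free acid or alkoxide.

Further compounds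
F1 | step 11 | (4S,5R)-5-[3-methoxy-4-(triisopropylsilyloxy)phenyl]-4-[(triethylsilyloxy)methyl]oxolan-2-one | COc1cc([C@@H]2OC(=O)C[C@H]2CO[Si](CC)(CC)CC)ccc1O[Si](C(C)C)(C(C)C)C(C)C
F2 | step 11 | 3-{[3,5-dimethoxy-4-(prop-2-enyloxy)phenyl](hydroxy)methyl} derivative of F1 (mixture at C8' and C7') | COc1cc([C@@H]2OC(=O)C(C(O)c3cc(OC)c(OCC=C)c(OC)c3)[C@H]2CO[Si](CC)(CC)CC)ccc1O[Si](C(C)C)(C(C)C)C(C)C
F3 | step 11 | 3-[3,5-dimethoxy-4-(prop-2-enyloxy)benzoyl] derivative of F1 (C8' epimerisable) | COc1cc([C@@H]2OC(=O)C(C(=O)c3cc(OC)c(OCC=C)c(OC)c3)[C@H]2CO[Si](CC)(CC)CC)ccc1O[Si](C(C)C)(C(C)C)C(C)C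
F4 | step 18 | ethyl 3-[4-(tert-butyldimethylsilyloxy)-3,5-dimethoxyphenyl]-3-oxopropanoate | CCOC(=O)CC(=O)c1cc(OC)c(O[Si](C)(C)C(C)(C)C)c(OC)c1
F5 | step 18 | ethyl 2-bromo-3-[4-(tert-butyldimethylsilyloxy)-3,5-dimethoxyphenyl]-3-oxopropanoate | CCOC(=O)C(Br)C(=O)c1cc(OC)c(O[Si](C)(C)C(C)(C)C)c(OC)c1
F6 | step 18 | α-aryloxy β-keto ester from 21 and F5 (C8'' unassigned) | COc1cc([C@@H]2OC[C@@H]3[C@H]2CO[C@@H]3c2cc(OC)c(OC(C(=O)OCC)C(=O)c3cc(OC)c(O[Si](C)(C)C(C)(C)C)c(OC)c3)c(OC)c2)ccc1O[Si](C(C)C)(C(C)C)C(C)C
F7 | step 18 | syn α-aryloxy β-hydroxy ethyl ester (8''S,7''R) | COc1cc([C@@H]2OC[C@@H]3[C@H]2CO[C@@H]3c2cc(OC)c(O[C@H](C(=O)OCC)[C@H](O)c3cc(OC)c(O[Si](C)(C)C(C)(C)C)c(OC)c3)c(OC)c2)ccc1O[Si](C(C)C)(C(C)C)C(C)C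
F8 | step 9 | 5-(bromomethyl)-1,3-dimethoxy-2-(prop-2-enyloxy)benzene | COc1cc(CBr)cc(OC)c1OCC=C
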